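Of the free catalyst charged to these flasks, the first 0.73 µM seemed to earn nothing, and subtracting it became my whole reckoning for grey and teal.

| setting | south | west | south-east | grey | teal |
|---|---|---|---|---|---|
| starting material | 1 mM | 1 mM | 1 mM | 1.0 mM | 1.0 mM |
| coupling partner | 2 mM | 2 mM | 2 mM | 2.00 mM | 2.00 mM |
| free catalyst | 1.6 µM | 2.4 µM | 2.9 µM | 2.0 µM | 3.0 µM |
| impurity | 0.73 µM | 0.73 µM | 0.73 µM | 0.73 µM | 0.73 µM |
| remark | run made earlier | run made earlier | run made earlier |  |  |
| time |  |  |  | 2.5 min | 2.5 min |

| run | time / s | starting material / % | catalyst intermediate E / % | target / % | catalyst intermediate B / % |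
|---|---|---|---|---|---|
| south | 10.0 | 95.6 | 0.3 | 4.8 | 1.6 |
| south | 15.0 | 93.8 | 0.5 | 7.6 | 0 |
| south | 30.0 | 87.5 | 2.9 | 13.8 | 0 |
| south | 60.0 | 73.9 | 0.1 | 25.1 | 1.4 |
| south | 120 | 55.9 | 0.9 | 44.5 | 0.8 |
| west | 10.0 | 90.6 | 0.2 | 8.7 | 0 |
| west | 15.0 | 89.3 | 0 | 13.3 | 0.9 |
| west | 30.0 | 73.6 | 0.2 | 25.4 | 1.0 |
| west | 60.0 | 54.0 | 0 | 43.9 | 0 |
| west | 120 | 32.1 | 0 | 64.7 | 1.6 |
| south-east | 20.0 | 76.7 | 0.2 | 22.1 | 0 |
| south-east | 40.0 | 61.9 | 0.3 | 38.5 | 1.0 |
| south-east | 60.0 | 47.6 | 0 | 52.9 | 0 |
| south-east | 80.0 | 36.4 | 1.6 | 60.6 | 1.2 |
| south-east | 120 | 23.4 | 0.9 | 75.0 | 0 |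

(each reading ± 1 percentage point)

- the earlier runs were read with a standard deviation of 1 percentage point

- which of these there is most of at the end, counted by the starting material in it, grey (catalyst intermediate E / catalyst intermediate B / target / starting material)
- which of these there is most of at the end, counted by the starting material in it, teal (catalyst intermediate E / catalyst intermediate B / target / starting material)
- amount of the one of these that there is most of at the end, in percent of the starting material charged, grey
- amount of the one of these that there is most of at the end, in percent of the starting material charged, teal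

I treated the starting material in each earlier run as pseudo-first-order, so the logarithm of charged over left, divided by time, gave an apparent constant at the last reading: 0.00485 s⁻¹ south, 0.00947 s⁻¹ west and 0.0121 s⁻¹ south-east. From south to south-east the free catalyst grew 1.81 times but the constant 2.49 times, so I divided instead by the working catalyst, free catalyst minus impurity, which gave 5570 M⁻¹ s⁻¹, 5670 M⁻¹ s⁻¹ and 5580 M⁻¹ s⁻¹, with the scatter of 1 point in them.

Their mean, 5610 M⁻¹ s⁻¹, was my first answer, but it stretched a constant past the last reading. The same ratio read at 60.0 s averaged 5880 M⁻¹ s⁻¹, which is higher, so I carried the fall on to the asked time and obtained the turnover constant per working catalyst 5470 M⁻¹ s⁻¹. Since catalyst intermediates E and B mostly read near the scatter, I counted the converted material as target, which gave 64.7 % for grey and 84.5 % for teal.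

The forecast named target in both flasks, at 66 % for grey and 85 % for teal, reasoning that “the impurity appears to kill catalyst stoichiometrically”.

The flask gave target as the largest share in grey, at 63.3 %, and target in teal, at 82.5 %.

    catalyst intermediate C → released group + catalyst intermediate D (k = 1200 s⁻¹)
    catalyst intermediate E ⇌ free catalyst + target (K = 3.80 × 10⁻⁴ M, k = 770 s⁻¹)
    free catalyst + released group → spent catalyst A (k = 50.0 M⁻¹ s⁻¹)
    catalyst intermediate D → catalyst intermediate E (k = 160 s⁻¹)
    coupling partner + catalyst intermediate B → catalyst intermediate C (k = 4500 M⁻¹ s⁻¹)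
    starting material + free catalyst ⇌ catalyst intermediate A (K = 28000 M⁻¹, k = 38000 M⁻¹ s⁻¹)
    free catalyst + impurity → spent catalyst B (k = 1.50 × 10⁷ M⁻¹ s⁻¹)
    catalyst intermediate A → catalyst intermediate B (k = 37.0 s⁻¹)

In grey the impurity stood at 0 % of its charge at 1.25 min, with spent catalyst B at 36.5 % of the catalyst charged, the 36.5 % my subtraction had removed. While starting material went on turning into target, spent catalyst A rose from 8.47 % to 25.3 % of the catalyst charged by 2.50 min, and grey ended with 36.6 % starting material against the 35.3 % that 5470 M⁻¹ s⁻¹ had left.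

In a neighbouring flask, teal with free catalyst cut to 1.20 µM, the working catalyst is 0.470 µM, so 5470 M⁻¹ s⁻¹ gives 32.0 % target. The computed flask holds 32.2 % target, with 68 % starting material, the larger share.

The numbers in the tables are calculated with constants of no real substance, and the scatter is random.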